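## Plan

- The target is a 6,8-dihydroxy-3,4-dihydroisocoumarin (benzene ring A fused to lactone ring B) with a (10S)-10-methoxyundecyl chain at C3 (3R). The enabling feature is that C3 carries the ring oxygen O2 and lies between benzylic C4 and chain carbon C1'. With C1'=C2' as an alkene, C3–H is the allylic C–H bond of a but-3-enyl arene whose benzylic oxygen on C1 can reach it through a six-membered ring.
- Retrosynthetic cuts, in order: the C1 carbonyl back to a CH2 ether, C1'=C2' (cross-metathesis), O2–C3 (allylic C–H oxidation), C3–C4 (allylation of the orsellinate methyl group) and C8'–C9' (Grignard opening of propylene oxide).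
- Forward: ring A is bought as methyl orsellinate and is protected, allylated at the methyl group and reduced. Ring B closes in step 4, the chain is joined in step 7, and hydrogenation, C1 oxidation and deprotection finish the route.
- Stereochemistry: C3 comes from the chiral sulfoxide–oxazoline ligand on Pd(OAc)2 in step 4 (3S as the vinyl ether, 3R by descriptor once the chain is saturated, same geometry). C10' comes from (S)-propylene oxide.

Key step: step 4

Assumption: both antipodes of the aryl sulfoxide–oxazoline ligand are accessible, and the antipode that delivers the 3S ether is the one used in step 4.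

## Route

Step 1
Reactants: 1 methyl orsellinate (methyl 2,4-dihydroxy-6-methylbenzoate)
Product: 3 methyl 2,4-bis(methoxymethoxy)-6-methylbenzoate, via disodium bis-phenoxide 2 (not isolated)
Conditions: NaH (2.5 equiv), DMF, 0 °C; MOMCl (2.5 equiv), 0 °C to rt
Reagents that add atoms: chloromethyl methyl ether (MOMCl), COCCl
Why: Williamson-type O-alkylation of the bis-phenoxide, in which NaH in DMF also deprotonates the hydroxyl that is hydrogen-bonded to the ester, gives acetals that tolerate the base, hydride, Pd, Ru and chromium reagents used later.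

Step 2
Reactants: 3 methyl 2,4-bis(methoxymethoxy)-6-methylbenzoate; 4 allyl bromide (3-bromoprop-1-ene)
Product: 6 methyl 2-(but-3-en-1-yl)-4,6-bis(methoxymethoxy)benzoate, via benzylic lithium species 5 (not isolated)
Conditions: LiN(iPr)2 (1.2 equiv), THF, −78 °C; then 4, −78 °C to −40 °C
Reagents that add atoms: none
Why: Lateral lithiation removes a proton from the methyl group ortho to the ester, and the toluate anion should be alkylated by the allylic bromide (SN2) faster than it adds to the hindered ester of a second molecule at −78 °C.

Step 3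
Reactants: 6 methyl 2-(but-3-en-1-yl)-4,6-bis(methoxymethoxy)benzoate
Product: 7 [2-(but-3-en-1-yl)-4,6-bis(methoxymethoxy)phenyl]methanol
Conditions: LiAlH4, THF, 0 °C to rt; aqueous NaOH work-up
Reagents that add atoms: none
Why: Hydride reduction of the ester to the primary benzylic alcohol, since LiAlH4 is small enough for the doubly ortho-substituted ester and does not touch the isolated alkene or the acetals.

Step 4
Reactants: 7 [2-(but-3-en-1-yl)-4,6-bis(methoxymethoxy)phenyl]methanol
Product: 8 (3S)-3-ethenyl-6,8-bis(methoxymethoxy)isochromane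
Conditions: Pd(OAc)2 (10 mol %), chiral aryl sulfoxide–oxazoline ligand (10 mol %, antipode giving 3S), 2,5-dimethyl-1,4-benzoquinone (1.2 equiv), Ph2P(O)OH (10 mol %), toluene, 45 °C
Reagents that add atoms: none
Why: Ligated Pd(OAc)2 (divalent palladium) removes a hydrogen from the single allylic CH2 group to form a π-allylpalladium species, the benzylic hydroxyl attacks its internal terminus to make O2–C3, and the quinone returns zerovalent palladium to the divalent state. The closest known reaction type is the Pd(OAc)2/sulfoxide-catalysed enantioselective allylic C–H oxidation of terminal olefins carrying a tethered benzylic alcohol, which gives 3-vinylisochromans and to which 7 belongs. Ring B closes in a 6-exo mode, the allyl unit staying outside the ring as the vinyl group, whereas attack at the distal terminus would require an eight-membered ring. The new stereocenter C3 is set by the chiral ligand on palladium, which distinguishes the two faces of the π-allyl unit of an otherwise achiral substrate. The step needs branched regioselectivity and C–H cleavage in preference to alcohol oxidation, Wacker oxidation or diene formation; the two-carbon spacer between arene and alkene and the ortho hydroxymethyl group secure the six-membered closure, and the weak phosphinic acid co-catalyst should leave the acetals intact.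

Step 5
Reactants: 9 8-bromooct-1-ene; 10 (S)-propylene oxide [(2S)-2-methyloxirane]
Product: 12 (2S)-undec-10-en-2-ol, via oct-7-enylmagnesium bromide 11 (not isolated)
Conditions: Mg, THF, rt to 40 °C; then CuI (10 mol %), 10, −30 °C to 0 °C; aq NH4Cl
Reagents that add atoms: none
Why: CuI-catalysed SN2 opening of the terminal epoxide by the primary Grignard reagent at the unsubstituted carbon leaves the stereocenter unattacked, so the S configuration of 10 is carried into 12.

Step 6
Reactants: 12 (2S)-undec-10-en-2-ol
Product: 14 (10S)-10-methoxyundec-1-ene, via sodium alkoxide 13 (not isolated)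
Conditions: NaH, THF/DMF, 0 °C; MeI, rt
Reagents that add atoms: iodomethane, CI
Why: Williamson ether synthesis on the sodium alkoxide, in which the C–O bond of the stereocenter is not involved.

Step 7
Reactants: 8 (3S)-3-ethenyl-6,8-bis(methoxymethoxy)isochromane; 14 (10S)-10-methoxyundec-1-ene (3 equiv)
Product: 15 (3S)-3-[(1E,10S)-10-methoxyundec-1-en-1-yl]-6,8-bis(methoxymethoxy)isochromane
Conditions: second-generation Grubbs catalyst RuCl2(=CHPh)(PCy3)(H2IMes) (5 mol %), CH2Cl2, 40 °C, argon sweep
Reagents that add atoms: none
Why: Olefin cross-metathesis, in which the unhindered terminal alkene 14 engages the Grubbs catalyst quickly while the secondary allylic ether 8 homodimerizes slowly, so an excess of 14 and loss of ethene should drive the cross product; its alkene geometry is irrelevant and C3 is not touched.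

Step 8
Reactants: 15 (3S)-3-[(1E,10S)-10-methoxyundec-1-en-1-yl]-6,8-bis(methoxymethoxy)isochromane
Product: 16 (3R)-3-[(10S)-10-methoxyundecyl]-6,8-bis(methoxymethoxy)isochromane
Conditions: H2 (1 atm), Pt/C (5 wt %), EtOAc, rt
Reagents that add atoms: none
Why: Heterogeneous catalytic hydrogenation of the disubstituted alkene, with Pt/C chosen over Pd/C to spare the allylic C3–O and benzylic C1–O bonds from hydrogenolysis; C3 changes descriptor from S to R only because the saturated chain now ranks below C4.

Step 9
Reactants: 16 (3R)-3-[(10S)-10-methoxyundecyl]-6,8-bis(methoxymethoxy)isochromane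
Product: 17 (3R)-3-[(10S)-10-methoxyundecyl]-6,8-bis(methoxymethoxy)isochroman-1-one
Conditions: pyridinium chlorochromate [C5H5NH][CrO3Cl] (4 equiv), NaOAc, 4 Å molecular sieves, CH2Cl2, reflux
Reagents that add atoms: pyridinium chlorochromate, [O-][Cr](=O)(=O)Cl.c1cc[nH+]cc1
Why: Benzylic ether oxidation by hexavalent chromium should occur at C1, whose C–H bonds are activated both by O2 and by the electron-rich ring A, and not at C4, the acetal CH2 groups or C10'–H, while the acetate buffer protects the acid-labile acetals.

Step 10
Reactants: 17 (3R)-3-[(10S)-10-methoxyundecyl]-6,8-bis(methoxymethoxy)isochroman-1-one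
Product: 18 (3R)-6,8-dihydroxy-3-[(10S)-10-methoxyundecyl]isochroman-1-one (CNP0242607.1)
Conditions: HCl (1.25 M in MeOH), rt to 40 °C
Reagents that add atoms: none
Why: Acid-catalysed transacetalization to methanol removes both methoxymethyl groups as dimethoxymethane, while the secondary methyl ether is inert and the six-membered lactone, held by the hydrogen bond from the C8 hydroxyl, is the stable form under these conditions.

## Compound list

1 | methyl orsellinate (methyl 2,4-dihydroxy-6-methylbenzoate) | COC(=O)c1c(C)cc(O)cc1O | starting material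
2 | disodium bis-phenoxide of 1 [disodium 4-(methoxycarbonyl)-5-methylbenzene-1,3-bis(olate)] | COC(=O)c1c(C)cc([O-])cc1[O-].[Na+].[Na+] | intermediate
3 | methyl 2,4-bis(methoxymethoxy)-6-methylbenzoate | COC(=O)c1c(C)cc(OCOC)cc1OCOC | intermediate
4 | allyl bromide (3-bromoprop-1-ene) | C=CCBr | starting material
5 | methyl 2-(lithiomethyl)-4,6-bis(methoxymethoxy)benzoate | [Li]Cc1cc(OCOC)cc(OCOC)c1C(=O)OC | intermediate
6 | methyl 2-(but-3-en-1-yl)-4,6-bis(methoxymethoxy)benzoate | C=CCCc1cc(OCOC)cc(OCOC)c1C(=O)OC | intermediate
7 | [2-(but-3-en-1-yl)-4,6-bis(methoxymethoxy)phenyl]methanol | C=CCCc1cc(OCOC)cc(OCOC)c1CO | intermediate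
8 | (3S)-3-ethenyl-6,8-bis(methoxymethoxy)isochromane | C=C[C@@H]1Cc2cc(OCOC)cc(OCOC)c2CO1 | intermediate
9 | 8-bromooct-1-ene | C=CCCCCCCBr | starting material
10 | (S)-propylene oxide [(2S)-2-methyloxirane] | C[C@H]1CO1 | starting material
11 | oct-7-en-1-ylmagnesium bromide | C=CCCCCCC[Mg]Br | intermediate
12 | (2S)-undec-10-en-2-ol | C[C@H](O)CCCCCCCC=C | intermediate
13 | sodium (2S)-undec-10-en-2-olate | C[C@H]([O-])CCCCCCCC=C.[Na+] | intermediate
14 | (10S)-10-methoxyundec-1-ene | CO[C@@H](C)CCCCCCCC=C | intermediate
15 | (3S)-3-[(1E,10S)-10-methoxyundec-1-en-1-yl]-6,8-bis(methoxymethoxy)isochromane | CO[C@@H](C)CCCCCCC/C=C/[C@@H]1Cc2cc(OCOC)cc(OCOC)c2CO1 | intermediate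
16 | (3R)-3-[(10S)-10-methoxyundecyl]-6,8-bis(methoxymethoxy)isochromane | CO[C@@H](C)CCCCCCCCC[C@@H]1Cc2cc(OCOC)cc(OCOC)c2CO1 | intermediate
17 | (3R)-3-[(10S)-10-methoxyundecyl]-6,8-bis(methoxymethoxy)isochroman-1-one | CO[C@@H](C)CCCCCCCCC[C@@H]1Cc2cc(OCOC)cc(OCOC)c2C(=O)O1 | intermediate
18 | (3R)-6,8-dihydroxy-3-[(10S)-10-methoxyundecyl]isochroman-1-one | CO[C@@H](C)CCCCCCCCC[C@@H]1Cc2cc(O)cc(O)c2C(=O)O1 | target

## Step count and risks

Total steps: 10. Longest linear sequence: 8 steps (steps 1–4 and 7–10); the chain fragment takes 2 steps (5 and 6).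

Steps most likely to fail:

1. Step 4. Face selection at the π-allyl unit may be incomplete on this electron-rich, doubly ortho-substituted benzylic alcohol. β-Hydride elimination to the aryl diene, oxidation of the alcohol, or acid-induced ionization of the benzylic position may also compete with ring closure. The fallback sets out from 3, obtains the stereocenter by kinetic resolution and closes ring B at O2–C1 instead of O2–C3.
   - Lithiation of 3 as in step 2 and addition of anion 5 to acrolein at −78 °C should give, once the lithium alkoxide has closed onto the ester, racemic 3-ethenyl-6,8-bis(methoxymethoxy)isochroman-1-one F1.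
   - LiAlH4 in THF would open F1 to racemic 1-[2-(hydroxymethyl)-3,5-bis(methoxymethoxy)phenyl]but-3-en-2-ol F2.
   - Sharpless kinetic resolution (stoichiometric Ti(OiPr)4, D-(−)-diisopropyl tartrate, tBuOOH, 4 Å molecular sieves, CH2Cl2, −20 °C) should leave (2S)-1-[2-(hydroxymethyl)-3,5-bis(methoxymethoxy)phenyl]but-3-en-2-ol F3. The R carbinol would be consumed as the erythro epoxy alcohol (1R)-2-[2-(hydroxymethyl)-3,5-bis(methoxymethoxy)phenyl]-1-[(2S)-oxiran-2-yl]ethan-1-ol F4, at the cost of half of the material.
   - Selective mesylation of the primary, electron-rich benzylic hydroxyl of F3 (MsCl, Et3N, CH2Cl2, −20 °C to rt) and displacement by the secondary hydroxyl (6-exo-tet, C3–O bond untouched) would bring the route back at 8.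

2. Step 9. Prolonged heating with the chromium reagent may cause over-oxidation at benzylic C4 or acid-induced loss of the acetals before C1 is fully oxidized. The fallback sets out from 16 and raises C1 in two mild stages.
   - DDQ in CH2Cl2/pH 7 buffer at 0 °C abstracts hydride from C1, and water should trap the oxocarbenium ion as the lactol (3R)-3-[(10S)-10-methoxyundecyl]-6,8-bis(methoxymethoxy)isochroman-1-ol F5 (mixture of C1 epimers).
   - Oxidation of the lactol with PhI(OAc)2 and catalytic TEMPO in CH2Cl2 at rt would return the route at 17.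

3. Step 7. Turnover at the hindered allylic ether may be slow, self-metathesis of the chain olefin may consume the catalyst, and ruthenium hydride species from catalyst decay may move the double bond toward C3 and erase the stereocenter. The fallback sets out from 8 and 14 and forms C1'=C2' by carbonyl olefination.
   - Oxidative cleavage of the vinyl group of 8 (OsO4 cat., NaIO4, 2,6-lutidine, dioxane/water) would give (3S)-6,8-bis(methoxymethoxy)isochromane-3-carbaldehyde F6, to be used at once because the α-alkoxy aldehyde can epimerize.
   - Ozonolysis of 14 with NaBH4 work-up would give (9S)-9-methoxydecan-1-ol F7.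
   - A Mitsunobu reaction of F7 with 1-phenyl-1H-tetrazole-5-thiol (PPh3, diisopropyl azodicarboxylate, THF) should give 5-{[(9S)-9-methoxydecyl]sulfanyl}-1-phenyl-1H-tetrazole F8.
   - mCPBA would oxidize F8 to 5-{[(9S)-9-methoxydecyl]sulfonyl}-1-phenyl-1H-tetrazole F9.
   - Julia–Kocienski olefination of F6 with the anion of F9 (KN(SiMe3)2, DME, −60 °C to rt) should return the route at 15, which is hydrogenated as in step 8.

## Further compounds

F1 | step 4 | racemic 3-ethenyl-6,8-bis(methoxymethoxy)isochroman-1-one | C=CC1Cc2cc(OCOC)cc(OCOC)c2C(=O)O1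
F2 | step 4 | racemic 1-[2-(hydroxymethyl)-3,5-bis(methoxymethoxy)phenyl]but-3-en-2-ol | C=CC(O)Cc1cc(OCOC)cc(OCOC)c1CO
F3 | step 4 | (2S)-1-[2-(hydroxymethyl)-3,5-bis(methoxymethoxy)phenyl]but-3-en-2-ol | C=C[C@@H](O)Cc1cc(OCOC)cc(OCOC)c1CO
F4 | step 4 | (1R)-2-[2-(hydroxymethyl)-3,5-bis(methoxymethoxy)phenyl]-1-[(2S)-oxiran-2-yl]ethan-1-ol | C1O[C@@H]1[C@H](O)Cc1cc(OCOC)cc(OCOC)c1CO
F5 | step 9 | (3R)-3-[(10S)-10-methoxyundecyl]-6,8-bis(methoxymethoxy)isochroman-1-ol | CO[C@@H](C)CCCCCCCCC[C@@H]1Cc2cc(OCOC)cc(OCOC)c2C(O)O1
F6 | step 7 | (3S)-6,8-bis(methoxymethoxy)isochromane-3-carbaldehyde | O=C[C@@H]1Cc2cc(OCOC)cc(OCOC)c2CO1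
F7 | step 7 | (9S)-9-methoxydecan-1-ol | CO[C@@H](C)CCCCCCCCO
F8 | step 7 | 5-{[(9S)-9-methoxydecyl]sulfanyl}-1-phenyl-1H-tetrazole | CO[C@@H](C)CCCCCCCCSc1nnnn1-c1ccccc1
F9 | step 7 | 5-{[(9S)-9-methoxydecyl]sulfonyl}-1-phenyl-1H-tetrazole | CO[C@@H](C)CCCCCCCCS(=O)(=O)c1nnnn1-c1ccccc1
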